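**Retrosynthetic overview**
1. Target ⇐ formate→acetate exchange, Lindlar semi-hydrogenation and α-epoxidation of the macrocyclic enyne lactone 27.
2. Ten-membered ring and γ-lactone ⇐ intramolecular γ-chloroallylchromium addition to a C7 aldehyde (forms C6–C7, sets 6-Cl/7-O anti), then lactonization onto the C19 ester.
3. C7 aldehyde and 9-O-formate ⇐ periodate excision of the anomeric carbon of a 3-C-branched furanose; C2–C3 ⇐ acetylide addition, then oxidation/reduction.
4. Ring A ⇐ Diels–Alder reaction of sugar-derived (E)-enal 8 with aminosiloxy diene 11 (key step; sets C1 and C10).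
5. Enal 8 ⇐ diacetone-D-glucose (C9 = glucose C4; C8/C17 by aldol on the 3-ulose). Ring order: ring A, then ten-membered ring and lactone in one operation, epoxide last.

Assumption: atoms carry briarane-type labels (C1–C14 ring carbons, C15 = C1 methyl, C16 = exocyclic CH2, C17/C18/C19 = lactone α-carbon/its methyl/carbonyl, C20 = C11 methyl); β is the ring A face bearing C15.

**Step 1**
Reactants: 1 1,2:5,6-di-O-isopropylidene-α-D-glucofuranose
Product: 2 1,2:5,6-di-O-isopropylidene-α-D-ribo-hexofuranos-3-ulose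
Conditions: Dess–Martin periodinane, CH2Cl2, rt
Reagents that add atoms: none
Why: Dess–Martin oxidation of the hindered secondary alcohol gives the ketone (future C8) without touching the acetonides or any stereocenter.

**Step 2**
Reactants: 2 the 3-ulose; 3 ethyl propanoate
Product: 5 ethyl (2R)-2-[3-O-TBS-1,2:5,6-di-O-isopropylidene-α-D-allofuranos-3-C-yl]propanoate, via lithium aldolate 4 (not isolated)
Conditions: LiN(iPr)2, THF/DMPU (4:1), −78 °C, 3; then 2; then TBSOTf, −78 → 0 °C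
Reagents that add atoms: tert-butyldimethylsilyl trifluoromethanesulfonate (TBSOTf), CC(C)(C)[Si](C)(C)OS(=O)(=O)C(F)(F)F
Why: Aldol addition of the Z(O)-enolate to the convex β-face of the cis-fused bicyclic ketone (anti to the 1,2-acetonide) sets C8, a closed transition state with the enolate hydrogen over the furanose ring and the ester toward C7 sets C17 (modest control expected, minor epimer removed), and the tertiary aldolate is silylated in situ.

**Step 3**
Reactants: 5 the silylated aldol adduct; 6 2-(triphenylphosphoranylidene)propanal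
Product: 8 (E)-enal (C10=C1 alkene bearing C15 and the C2 aldehyde), via C10 aldehyde 7 (not isolated)
Conditions: H5IO6, EtOAc, rt; filter; then 6, CH2Cl2, rt → 40 °C
Reagents that add atoms: none
Why: Periodic acid hydrolyses only the terminal acetonide and cleaves the glycol to the C10 aldehyde, and Wittig olefination with the formyl-stabilised ylide gives the E-enal (CHO trans to C9) without epimerising C9.

**Step 4**
Reactants: 9 (E)-4-(dimethylamino)but-3-en-2-one
Product: 10 (E)-1-(dimethylamino)pent-1-en-3-one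
Conditions: LiN(iPr)2, THF, −78 °C; MeI
Reagents that add atoms: iodomethane, CI
Why: Alkylation of the kinetic lithium enolate of the vinylogous amide at its methyl group installs the future C20.

**Step 5**
Reactants: 10 (E)-1-(dimethylamino)pent-1-en-3-one
Product: 11 (1E,3Z)-3-(tert-butyldimethylsilyloxy)-N,N-dimethylpenta-1,3-dien-1-amine
Conditions: KN(SiMe3)2, THF, −78 °C; TBSCl
Reagents that add atoms: tert-butyldimethylsilyl chloride (TBSCl), CC(C)(C)[Si](C)(C)Cl
Why: O-silylation of the potassium Z-enolate gives the 1-amino-3-siloxy diene with the terminal methyl on the outside, as needed for a reactive s-cis diene.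

**Step 6 (key step)**
Reactants: 8 the (E)-enal; 11 the aminosiloxy diene
Product: 12 Diels–Alder adduct (ring A with 1β-CH3, 1α-CHO, 10α-H, 11α-CH3, 14α-NMe2, C12=C13 silyl enol ether)
Conditions: toluene, 70 °C, sealed tube (2 equiv of 11)
Reagents that add atoms: none
Why: Diels–Alder cycloaddition in which diene polarisation joins C11 to the enal β-carbon C10, suprafacial addition to the E-alkene fixes C1 relative to C10, and the diene adds anti to the quaternary C8 with H9 eclipsing the alkene (allylic strain) so that C9 sets C10 and C1; C11 and C14 are not needed as formed.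

**Step 7**
Reactants: 13 1,3-dichloropropan-2-one; 14 ethynylmagnesium bromide
Product: 15 1-chloro-2-(chloromethyl)but-3-yn-2-ol
Conditions: THF, −78 °C; cold 1 M HCl
Reagents that add atoms: none
Why: Grignard 1,2-addition to the electrophilic ketone, quenched cold so that the chlorohydrin alkoxide does not close to an epoxide.

**Step 8**
Reactants: 15 1-chloro-2-(chloromethyl)but-3-yn-2-ol
Product: 16 (E)-1-chloro-2-(chloromethyl)but-1-en-3-yne (E/Z mixture, E drawn)
Conditions: Burgess reagent, benzene, 50 °C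
Reagents that add atoms: none
Why: Burgess dehydration (syn elimination of the sulfamate ester) of the tertiary propargylic alcohol gives the chloroenyne, whose alkene geometry is irrelevant because the allylchromium formed in step 15 equilibrates.

**Step 9**
Reactants: 12 the Diels–Alder adduct; 16 the chloroenyne
Product: 18 ring A enone carrying the C2 propargylic alcohol (C2 epimers, 11α-CH3), via lithium propargylic alkoxide 17 (not isolated)
Conditions: 16, LiN(SiMe3)2, THF, −78 °C; then 12; then 1 M HCl, THF, 0 °C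
Reagents that add atoms: none
Why: Lithium acetylide 1,2-addition to the non-enolisable neopentyl aldehyde while the ring ketone is masked, then hydrolysis of the silyl enol ether and E1cB loss of dimethylamine to unveil the C12 enone (C13=C14).

**Step 10**
Reactants: 18 the 11α-methyl enone
Product: 20 the 11β-methyl enone (C2 epimers), via dilithium dienolate 19 (not isolated)
Conditions: LiN(SiMe3)2 (2.2 equiv), THF, −78 → −40 °C; then AcOH, −78 °C
Reagents that add atoms: none
Why: Enolisation to the cross-conjugated dienolate and kinetic protonation on the α-face (delivered by the α-disposed C2 hydroxyl and opposite the pseudoaxial C10 substituent) inverts C11.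

**Step 11**
Reactants: 20 the 11β-methyl enone
Product: 21 C2 ynone
Conditions: Dess–Martin periodinane, pyridine, CH2Cl2, 0 °C
Reagents that add atoms: none
Why: Dess–Martin oxidation of the propargylic alcohol removes the C2 epimer mixture under buffered conditions that leave C11 untouched.

**Step 12**
Reactants: 21 the ynone enone
Product: 22 C2,C12 diol (C2 as in the target, 12β-OH)
Conditions: NaBH4, CeCl3·7H2O, MeOH, −78 → −40 °C
Reagents that add atoms: none
Why: Luche 1,2-reduction in which hydride attacks C2 in the Felkin–Anh sense (anti to C10, carbonyl oxygen beside C14) and attacks C12 from the α-face opposite the pseudoaxial C10 substituent.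

**Step 13**
Reactants: 22 the diol
Product: 23 2,12-diacetate
Conditions: Ac2O, Et3N, DMAP (cat.), CH2Cl2, 0 °C → rt
Reagents that add atoms: acetic anhydride, CC(=O)OC(C)=O
Why: DMAP-catalysed acetylation of both secondary alcohols installs two of the three target acetates.

**Step 14**
Reactants: 23 the diacetate
Product: 25 C7 aldehyde 9-O-formate, via furanose lactol diol 24 (not isolated)
Conditions: TFA/H2O (9:1), 0 °C, 30 min; concentrate; then NaIO4, THF/pH 7 buffer, 0 °C
Reagents that add atoms: none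
Why: Acid hydrolysis of the 1,2-acetonide and Malaprade cleavage of the hemiacetal glycol excise the anomeric carbon, leaving a non-enolisable C7 aldehyde and O9 capped as a formate, while the tertiary TBS ether keeps C8–OH out of the glycol cleavage.

**Step 15**
Reactants: 25 the aldehyde formate
Product: 27 macrocyclic enyne γ-lactone (6-Cl, 8-OTBS, 9-formate, 2,12-diacetate), via macrocyclic hydroxy ester 26 (not isolated)
Conditions: CrCl2 (10 equiv), LiI (0.2 equiv), THF/DMF (9:1), rt, syringe-pump addition to 2 mM; aqueous work-up; then PPTS (cat.), benzene, 50 °C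
Reagents that add atoms: none
Why: Intramolecular Nozaki–Hiyama allylation in which the γ-chloroallylchromium reacts at its chlorine-bearing terminus through a chair transition state (6-Cl/7-O anti) on the Felkin–Anh face of the α-silyloxy aldehyde (C9 inside, sets C7) to close the ten-membered ring, and the γ-hydroxy ester then lactonises.

**Step 16**
Reactants: 27 the silylated macrolactone
Product: 28 8-hydroxy enyne lactone
Conditions: HF·pyridine, THF/pyridine, 0 °C → rt
Reagents that add atoms: none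
Why: Fluoride-mediated desilylation frees the tertiary C8 alcohol before the acid-sensitive epoxide is introduced.

**Step 17**
Reactants: 28 the enyne lactone
Product: 29 13α,14α-epoxide
Conditions: mCPBA, Na2HPO4, CH2Cl2, 0 °C → rt
Reagents that add atoms: 3-chloroperoxybenzoic acid (mCPBA), OOC(=O)c1cccc(Cl)c1
Why: Prilezhaev epoxidation of the only electron-rich alkene (the exocyclic alkene is deactivated by the allylic chloride and the alkyne) from the α-face, anti to the β-acetate at C12 and the β-methyl at C1.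

**Step 18**
Reactants: 29 the epoxy enyne
Product: 30 (3Z)-diene 9-formate
Conditions: H2 (1 atm), Pd/CaCO3 poisoned with Pb(OAc)2, quinoline, EtOAc, rt
Reagents that add atoms: none
Why: Lindlar semi-hydrogenation adds hydrogen syn to the ring alkyne to give the Z-alkene, with quinoline suppressing over-reduction and allylic C–Cl hydrogenolysis.

**Step 19**
Reactants: 30 the diene formate
Product: 32 CNP0274383.1 (target), via C9 alcohol 31 (not isolated)
Conditions: KHCO3, MeOH, 0 °C; concentrate; then Ac2O, pyridine, DMAP (cat.), CH2Cl2, 0 °C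
Reagents that add atoms: acetic anhydride, CC(=O)OC(C)=O
Why: Chemoselective methanolysis of the formate (much faster than the acetates) followed by acetylation of the secondary C9 alcohol, which the tertiary C8 alcohol does not undergo.

**Compound list**
1 | 1,2:5,6-di-O-isopropylidene-α-D-glucofuranose (diacetone-D-glucose) | CC1(C)OC[C@@H](O1)[C@H]2O[C@@H]3OC(C)(C)O[C@@H]3[C@H]2O | starting material
2 | 1,2:5,6-di-O-isopropylidene-α-D-ribo-hexofuranos-3-ulose | CC1(C)OC[C@@H](O1)[C@H]2O[C@@H]3OC(C)(C)O[C@@H]3C2=O | intermediate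
3 | ethyl propanoate | CCC(=O)OCC | starting material
4 | lithium 3-alkoxide of ethyl (2R)-2-(1,2:5,6-di-O-isopropylidene-α-D-allofuranos-3-C-yl)propanoate | CC1(C)OC[C@@H](O1)[C@H]2O[C@@H]3OC(C)(C)O[C@@H]3[C@@]2(O[Li])[C@@H](C)C(=O)OCC | intermediate
5 | ethyl (2R)-2-[3-O-(tert-butyldimethylsilyl)-1,2:5,6-di-O-isopropylidene-α-D-allofuranos-3-C-yl]propanoate | CC1(C)OC[C@@H](O1)[C@H]2O[C@@H]3OC(C)(C)O[C@@H]3[C@@]2(O[Si](C)(C)C(C)(C)C)[C@@H](C)C(=O)OCC | intermediate
6 | 2-(triphenylphosphoranylidene)propanal | CC(C=O)=P(c1ccccc1)(c1ccccc1)c1ccccc1 | starting material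
7 | C10 aldehyde: ethyl (2R)-2-[3-O-TBS-1,2-O-isopropylidene-α-D-ribo-pentodialdo-1,4-furanos-3-C-yl]propanoate | O=C[C@H]1O[C@@H]2OC(C)(C)O[C@@H]2[C@@]1(O[Si](C)(C)C(C)(C)C)[C@@H](C)C(=O)OCC | intermediate
8 | (E)-enal: aldehyde carbon of 7 extended to CH=C(CH3)–CHO, CHO trans to C9 | O=C/C(C)=C/[C@H]1O[C@@H]2OC(C)(C)O[C@@H]2[C@@]1(O[Si](C)(C)C(C)(C)C)[C@@H](C)C(=O)OCC | intermediate
9 | (E)-4-(dimethylamino)but-3-en-2-one | CC(=O)/C=C/N(C)C | starting material
10 | (E)-1-(dimethylamino)pent-1-en-3-one | CCC(=O)/C=C/N(C)C | intermediate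
11 | (1E,3Z)-3-(tert-butyldimethylsilyloxy)-N,N-dimethylpenta-1,3-dien-1-amine | C/C=C(O[Si](C)(C)C(C)(C)C)/C=C/N(C)C | intermediate
12 | Diels–Alder adduct: ring A with 1β-CH3, 1α-CHO, 10α-H (furanosyl unit β), 11α-CH3, 12-OTBS enol ether (C12=C13), 14α-NMe2 | O=C[C@]1(C)[C@H]([C@H](C)C(O[Si](C)(C)C(C)(C)C)=C[C@@H]1N(C)C)[C@H]2O[C@@H]3OC(C)(C)O[C@@H]3[C@@]2(O[Si](C)(C)C(C)(C)C)[C@@H](C)C(=O)OCC | intermediate
13 | 1,3-dichloropropan-2-one | ClCC(=O)CCl | starting material
14 | ethynylmagnesium bromide | C#C[Mg]Br | starting material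
15 | 1-chloro-2-(chloromethyl)but-3-yn-2-ol | ClCC(O)(CCl)C#C | intermediate
16 | (E)-1-chloro-2-(chloromethyl)but-1-en-3-yne (E/Z mixture, E drawn) | Cl/C=C(CCl)\C#C | intermediate
17 | lithium alkoxide of the C2 propargylic alcohol from 12 and 16 (C2 epimers) | Cl/C=C(CCl)\C#CC(O[Li])[C@]1(C)[C@H]([C@H](C)C(O[Si](C)(C)C(C)(C)C)=C[C@@H]1N(C)C)[C@H]2O[C@@H]3OC(C)(C)O[C@@H]3[C@@]2(O[Si](C)(C)C(C)(C)C)[C@@H](C)C(=O)OCC | intermediate
18 | ring A enone (C12 ketone, C13=C14), 11α-CH3, C2 propargylic alcohol (C2 epimers) | Cl/C=C(CCl)\C#CC(O)[C@]1(C)[C@H]([C@H](C)C(=O)C=C1)[C@H]2O[C@@H]3OC(C)(C)O[C@@H]3[C@@]2(O[Si](C)(C)C(C)(C)C)[C@@H](C)C(=O)OCC | intermediate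
19 | dilithium salt of 18: C2 alkoxide and C11=C12 dienolate | Cl/C=C(CCl)\C#CC(O[Li])[C@]1(C)[C@H](C(C)=C(O[Li])C=C1)[C@H]2O[C@@H]3OC(C)(C)O[C@@H]3[C@@]2(O[Si](C)(C)C(C)(C)C)[C@@H](C)C(=O)OCC | intermediate
20 | 11β-methyl epimer of 18 (C2 epimers) | Cl/C=C(CCl)\C#CC(O)[C@]1(C)[C@H]([C@@H](C)C(=O)C=C1)[C@H]2O[C@@H]3OC(C)(C)O[C@@H]3[C@@]2(O[Si](C)(C)C(C)(C)C)[C@@H](C)C(=O)OCC | intermediate
21 | C2 ynone of 20 | Cl/C=C(CCl)\C#CC(=O)[C@]1(C)[C@H]([C@@H](C)C(=O)C=C1)[C@H]2O[C@@H]3OC(C)(C)O[C@@H]3[C@@]2(O[Si](C)(C)C(C)(C)C)[C@@H](C)C(=O)OCC | intermediate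
22 | C2,C12 diol (C2 as in target, 12β-OH) | Cl/C=C(CCl)\C#C[C@@H](O)[C@]1(C)[C@H]([C@@H](C)[C@@H](O)C=C1)[C@H]2O[C@@H]3OC(C)(C)O[C@@H]3[C@@]2(O[Si](C)(C)C(C)(C)C)[C@@H](C)C(=O)OCC | intermediate
23 | 2,12-diacetate of 22 | Cl/C=C(CCl)\C#C[C@@H](OC(C)=O)[C@]1(C)[C@H]([C@@H](C)[C@@H](OC(C)=O)C=C1)[C@H]2O[C@@H]3OC(C)(C)O[C@@H]3[C@@]2(O[Si](C)(C)C(C)(C)C)[C@@H](C)C(=O)OCC | intermediate
24 | furanose lactol diol (free C6 hemiacetal OH, anomers, and C7 OH) | Cl/C=C(CCl)\C#C[C@@H](OC(C)=O)[C@]1(C)[C@H]([C@@H](C)[C@@H](OC(C)=O)C=C1)[C@H]2OC(O)[C@H](O)[C@@]2(O[Si](C)(C)C(C)(C)C)[C@@H](C)C(=O)OCC | intermediate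
25 | C7 aldehyde 9-O-formate (C8 bears CHO, OTBS and the propanoate arm) | Cl/C=C(CCl)\C#C[C@@H](OC(C)=O)[C@]1(C)[C@H]([C@@H](C)[C@@H](OC(C)=O)C=C1)[C@@H](OC=O)[C@](C=O)(O[Si](C)(C)C(C)(C)C)[C@@H](C)C(=O)OCC | intermediate
26 | macrocyclic γ-hydroxy ester (ten-membered enyne ring, 6-Cl and 7-OH anti) | C=C1C#C[C@@H](OC(C)=O)[C@]2(C)[C@H]([C@@H](C)[C@@H](OC(C)=O)C=C2)[C@@H](OC=O)[C@]([C@@H](O)[C@H]1Cl)(O[Si](C)(C)C(C)(C)C)[C@@H](C)C(=O)OCC | intermediate
27 | macrocyclic enyne γ-lactone, 8-O-TBS, 9-O-formyl, 2,12-di-O-acetyl, 6-chloro | C=C1C#C[C@@H](OC(C)=O)[C@]2(C)[C@H]([C@@H](C)[C@@H](OC(C)=O)C=C2)[C@@H](OC=O)[C@]2(O[Si](C)(C)C(C)(C)C)[C@@H](C)C(=O)O[C@H]2[C@H]1Cl | intermediate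
28 | 8-hydroxy enyne lactone (TBS removed) | C=C1C#C[C@@H](OC(C)=O)[C@]2(C)[C@H]([C@@H](C)[C@@H](OC(C)=O)C=C2)[C@@H](OC=O)[C@]2(O)[C@@H](C)C(=O)O[C@H]2[C@H]1Cl | intermediate
29 | 13α,14α-epoxide of 28 | C=C1C#C[C@@H](OC(C)=O)[C@]2(C)[C@H]([C@@H](C)[C@@H](OC(C)=O)[C@@H]3O[C@@H]32)[C@@H](OC=O)[C@]2(O)[C@@H](C)C(=O)O[C@H]2[C@H]1Cl | intermediate
30 | (3Z)-diene 9-formate | C=C1/C=C\[C@@H](OC(C)=O)[C@]2(C)[C@H]([C@@H](C)[C@@H](OC(C)=O)[C@@H]3O[C@@H]32)[C@@H](OC=O)[C@]2(O)[C@@H](C)C(=O)O[C@H]2[C@H]1Cl | intermediate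
31 | 9-hydroxy compound (formate removed) | C=C1/C=C\[C@@H](OC(C)=O)[C@]2(C)[C@H]([C@@H](C)[C@@H](OC(C)=O)[C@@H]3O[C@@H]32)[C@@H](O)[C@]2(O)[C@@H](C)C(=O)O[C@H]2[C@H]1Cl | intermediate
32 | CNP0274383.1 | C=C1/C=C\[C@@H](OC(C)=O)[C@]2(C)[C@H]([C@@H](C)[C@@H](OC(C)=O)[C@@H]3O[C@@H]32)[C@@H](OC(C)=O)[C@]2(O)[C@@H](C)C(=O)O[C@H]2[C@H]1Cl | target

**Step count and risks**
Total steps: 19. Longest linear sequence: 15 steps (1, 2, 3, 6, 9–19, from diacetone-D-glucose).

Risk 1, step 15 (ring closure). The chain held straight by the alkyne may not close, or the Felkin–Anh and anti preferences may not survive in the macrocyclic transition state. The fallback sets out from 25 and bends the chain first. Semi-hydrogenation (H2, Pd/CaCO3 poisoned with Pb(OAc)2, quinoline) gives the Z-dienyl aldehyde F1. CrCl2/LiI under high dilution then closes the ring to the Z-diene macrocyclic hydroxy ester F2, which PPTS lactonises to the Z-diene lactone F3. HF·pyridine gives the desilylated Z-diene lactone F4. Buffered mCPBA at low conversion, relying on the deactivation of the diene by its allylic chloride and acetate, epoxidises the ring A alkene and rejoins the route at 30.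

Risk 2, step 6 (cycloaddition on a hindered, β-branched α-methyl enal). The fallback sets out from 8 and replaces the thermal cycloaddition by a Lewis-acid-driven stepwise annulation. Pent-1-en-3-one with TBSOTf/Et3N gives (Z)-3-(tert-butyldimethylsilyloxy)penta-1,3-diene F5. With Me2AlCl in CH2Cl2 at −78 °C, F5 and 8 undergo Mukaiyama–Michael addition and ring closure to the silyl enol ether aldehyde F6. Saegusa–Ito oxidation (Pd(OAc)2, MeCN), done before any allylic chloride is present, gives the enone aldehyde F7. Aldehyde-selective alkynylation with 16 (Zn(OTf)2, Et3N, toluene) leaves the enone untouched and rejoins the route at 18.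

Risk 3, step 10 (C11 inversion by kinetic protonation). The proton may return on the β-face and regenerate 18.

**Further compounds**
F1 | step 15 | Z-dienyl aldehyde (alkyne of 25 reduced to the 3Z alkene) | Cl/C=C(CCl)\C=C/[C@@H](OC(C)=O)[C@]1(C)[C@H]([C@@H](C)[C@@H](OC(C)=O)C=C1)[C@@H](OC=O)[C@](C=O)(O[Si](C)(C)C(C)(C)C)[C@@H](C)C(=O)OCC
F2 | step 15 | Z-diene macrocyclic hydroxy ester | C=C1/C=C\[C@@H](OC(C)=O)[C@]2(C)[C@H]([C@@H](C)[C@@H](OC(C)=O)C=C2)[C@@H](OC=O)[C@]([C@@H](O)[C@H]1Cl)(O[Si](C)(C)C(C)(C)C)[C@@H](C)C(=O)OCC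
F3 | step 15 | Z-diene lactone (8-O-TBS, 9-formate) | C=C1/C=C\[C@@H](OC(C)=O)[C@]2(C)[C@H]([C@@H](C)[C@@H](OC(C)=O)C=C2)[C@@H](OC=O)[C@]2(O[Si](C)(C)C(C)(C)C)[C@@H](C)C(=O)O[C@H]2[C@H]1Cl
F4 | step 15 | desilylated Z-diene lactone | C=C1/C=C\[C@@H](OC(C)=O)[C@]2(C)[C@H]([C@@H](C)[C@@H](OC(C)=O)C=C2)[C@@H](OC=O)[C@]2(O)[C@@H](C)C(=O)O[C@H]2[C@H]1Cl
F5 | step 6 | (Z)-3-(tert-butyldimethylsilyloxy)penta-1,3-diene | C/C=C(O[Si](C)(C)C(C)(C)C)/C=C
F6 | step 6 | silyl enol ether aldehyde (ring A, C12=C13 enol ether, C14H2) | O=C[C@]1(C)[C@H]([C@H](C)C(O[Si](C)(C)C(C)(C)C)=CC1)[C@H]2O[C@@H]3OC(C)(C)O[C@@H]3[C@@]2(O[Si](C)(C)C(C)(C)C)[C@@H](C)C(=O)OCC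
F7 | step 6 | enone aldehyde | O=C[C@]1(C)[C@H]([C@H](C)C(=O)C=C1)[C@H]2O[C@@H]3OC(C)(C)O[C@@H]3[C@@]2(O[Si](C)(C)C(C)(C)C)[C@@H](C)C(=O)OCC
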